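The readings are calculated for substances that don't exist.

In a one-step world, with Dx + Kj giving Uv + Ty and nothing further, Uv climbs until a charge is spent. The runs below showed a rise and a fall instead.

| flask | Dx | Kj | remark | time |
|---|---|---|---|---|
| elm | 0.070 M | 0.055 M | run made earlier |  |
| alder | 0.11 M | 0.055 M | run made earlier |  |
| birch | 0.050 M | 0.083 M | run made earlier |  |
| flask | 0.050 M | 0.0550 M |  | 15 d |

- elm (time / d: Uv / %, Ek / %): 0.167: 6.1, 0; 0.417: 8.3, 0.5; 1.04: 6.3, 3.9; 2.50: 1.9, 5.4; 6.00: 2.3, 10.4; 15.0: 0.5, 9.6
- alder (time / d: Uv / %, Ek / %): 0.167: 5.8, 0; 0.417: 8.0, 2.6; 1.04: 6.1, 2.2; 2.50: 2.4, 5.7; 6.00: 0.3, 4.3; 15.0: 1.3, 6.9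
- birch (time / d: Uv / %, Ek / %): 0.167: 9.3, 1.2; 0.500: 13.7, 2.4; 1.67: 5.5, 5.6; 5.00: 0, 8.5; 15.0: 0, 10.8

(standard deviation of a reading: 1 percentage point)

- when, up to 15 d, the flask holds most Uv
- the amount of Uv, in percent of the Dx charged, at that time

One pair of numbers looked wrong to me. Alder was charged with 0.11 M of Dx and elm with 0.070 M, yet their top Uv readings were 8.0% and 8.3%, equal within the scatter of 1 percentage point.

I reckoned only the top of the curve, where making equals using (the steady-state condition). Counted in percent of the Dx charged, making goes with [Kj] and the share of Dx left, so the Dx charge cancels. If using is first order in [Uv], the top follows [Kj], corrected by what has been consumed by then. Birch differed from elm in both charges; its top reading over elm's was 1.65, against 1.51 in [Kj].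

I therefore took the holding figure, the top Uv share per unit of [Kj] charged, from birch, which has the flask's Dx charge: 1.65 M⁻¹, a reading. For the flask this gave 9.08%. The time I did not reckon: I guessed it between the times of the top readings in elm and birch, 0.417 d and 0.500 d.

The forecast said 0.45 d and 8.2%, less than my figure, reasoning that “The flask has the same Kj” as elm and alder.

The flask reached 9.85% at 0.476 d. Uv's half-life by turning into Vy, 0.20 d, is shorter than by turning into Ek, 1.7 d. The computed top over the flask's [Kj] charged came to 1.79 M⁻¹, against the reading of 1.65 M⁻¹ from birch.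

    Dx + Kj → Uv + Ty (k = 0.00783 M⁻¹ min⁻¹)
    Uv → Ek (k = 2.82 × 10⁻⁴ min⁻¹)
    Uv → Vy (k = 0.00238 min⁻¹)

For the neighbour flask with 0.14 M of Kj, the holding figure gave 23.1%. The computed top there was 20.4%.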